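Remarks on the chemistry
- Atom labels used throughout: ring C1 carries the side chain, C2 the methylidene, C3 the allylic bromine, C4 is CH2, C5 carries the second bromine, C6 is the gem-dimethyl carbon; chain C7, C8, C9 (carbinol), C10=C11 (vinyl). In every SMILES below the C1 chain and the C5 bromine are on one ring face and the C3 bromine on the other.
- Assumption: (S)-linalool of high enantiomeric purity is used; its optical purity fixes that of C9, because no later step touches that centre.
- Consistency check: the stereo-structures of 2, 9, 12 and 21 agree with one another and need no correction. The CIP descriptor at C1 changes (R in 12 and 13, S in 15–17, R in 19 and 20, S in 21) only because neighbour priorities change, not the configuration.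
- Stoichiometry of the zinc reagent: 9 holds two side chains on one zinc atom, so two molecules of 8 are consumed for each molecule of 9, and only one of the two chains is transferred in step 6. This is accepted because the chain comes in four steps from an inexpensive terpene alcohol. In step 6 the zinc reagent 9 is the limiting component and the inexpensive dienone 2 is used in slight excess.
- Design choices made for safety: the methylidene is unveiled by quaternisation–elimination at the ketone stage, so that no amine oxide ever meets the boronate (amine oxides oxidise C–B bonds). The C3 carbinol is set by a reagent-controlled reduction, because an axial C5 boronate would shield the ring face that a substrate-controlled hydride must use. The iodide for 9 is made by a thiohydroxamate radical chain, which leaves the vinyl group alone.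

## Structural features

The target is a monocyclic brominated sesquiterpenoid: one cyclohexane ring (C1–C6) joined through the C7–C8 ethylene bridge to an acyclic tertiary vinyl carbinol (C9, S), with no ring fusion. The ring carries an exocyclic methylidene at C2, a secondary allylic bromide at C3, a second secondary bromide at C5 and a quaternary gem-dimethyl carbon C6 between C5 and C1. The ring stereocentres C1, C3 and C5 sit at alternate positions, so none is adjacent to another; the C1 chain and C5 bromine are cis (both equatorial in the chair), the C3 bromine is trans to both and therefore axial, and C9 is insulated from the ring by two methylenes. The fragile groups are the axial allylic C3 bromide (ionisation, SN2' shift to the primary allylic bromide, elimination), the tertiary allylic alcohol (ionisation and allylic transposition) and the two alkenes (electrophiles). The real difficulty is the equatorial C5 bromide on a neopentyl-type carbon, which no SN2 displacement will deliver, together with relating C1, C3 and C5 across a ring that offers no neighbouring stereocentre to lean on. The key step exploits the sequence C6 (quaternary)–C1 (chain)–C2 (one-carbon branch)–C3 (heteroatom), which is the γ, β, α and carbonyl carbon of a 4,4-dimethylcyclohexenone: C1–C7 and C2–CH2 are made by conjugate addition and enolate capture on the symmetrical dienone, whose second enone arm (C4=C5) stays as the handle for C5 and whose carbonyl is the handle for C3.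

## Logic of the disconnections

21 to 20: the C3–Br bond is cut back to an equatorial C3–OH of opposite configuration. The allylic bromide is the most labile group and is therefore made last. The forward step must be a clean SN2 inversion, must not drift to the SN2' product and must leave the tertiary C9–OH alone.

20 to 19 and 17 to 16: only O–Si bonds are involved. Both hydroxyls must be masked while an aryllithium is present; one silyl type on both oxygens lets a single fluoride step release them.

19 to 17: the C5–Br bond is cut to a C5–B bond of opposite configuration. A neopentyl secondary bromide cannot be made by substitution at carbon, but a boronate can be brominated with inversion at carbon. This turns the hardest centre into one that an enone can deliver; the forward step needs a stereospecific two-electron pathway at a hindered boron.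

16 to 15: the C3–H bond is cut to the C3 ketone. The demand is hydride delivery to the face that gives the C3–O bond cis to the C1 chain, under reagent control.

15 to 13 (through 14): the C2=CH2 double bond is traced to a C2–CH2–N unit by elimination of the amine. Doing this next to the ketone makes the elimination trivial and avoids an amine oxide in the presence of boron.

13 to 12: the C5–B bond is cut, revealing the second enone arm. Boron must add at C5 anti to the C1 chain, and the amino ketone must survive mild base.

12 to 2, 9 and 10 (key disconnection): C1–C7 and C2–CH2 are cut. Ten ring and branch carbons, the C1 and C2 stereocentres and the full side chain come from three simple pieces in one operation. The forward step needs catalyst-controlled face selectivity at C1 and efficient capture of a zinc enolate.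

2 to 1: one C=C bond is removed; the forward step is a dehydrogenation.

9 to 8: the two C–Zn bonds of 9 are traced to the C–I bonds of two molecules of 8 by iodine–zinc exchange, which must give a salt-free reagent.

8 to 6 (through 7): the C–I bond replaces a C–CO2H bond with loss of one carbon. The radical chain must not touch the vinyl group.

6 to 4 (through 5) and 4 to 3: the carboxyl carbon is traced to the trisubstituted alkene carbon of 3, and the O–Si bond to the free carbinol. The C9 stereocentre is thereby bought from the chiral pool; the oxidative cleavage must discriminate the electron-rich trisubstituted alkene from the vinyl group.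

## Other disconnections considered

Alternative 1: The cut is the C2–C3 ring bond. In the forward sense, divalent chromium (CrCl2) with catalytic NiCl2 would convert the vinyl iodide of the open-chain iodoalkenyl aldehyde A2 into a vinylchromium species that adds to the C3 aldehyde (Nozaki–Hiyama–Kishi closure), giving A1, which is identical with 16 of the chosen route.
- In its favour: the methylidene is in place from the start, so no Mannich base and no labile α-methylene ketone need be handled. The conditions should tolerate boronate, silyl ether and vinyl groups. Since it lands on 16, the last four steps are the same.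
- Against it here: A2 must carry C1, C5 and C9, including a secondary boronate beside a quaternary carbon, all set in an open chain without the conformational control of a ring. That would cost far more steps than one three-component coupling on a preformed ring. The C3 configuration would rest on substrate control in the ring closure, and chromium is used in stoichiometric amount.
- Comparison: on mechanism at C3 it may be the equal of the chosen plan, since a chair-like closure should favour the equatorial hydroxyl. On avoiding 15 it is better. On structure and step economy it is clearly behind.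

Alternative 2: The cut is the C8–C9 bond. In the forward sense, the carbamate A4 of (R)-but-3-en-2-ol would be lithiated and captured by the C8 pinacol boronate A5; 1,2-migration of C8 from boron to carbon and oxidation would give the tertiary vinyl carbinol A3.
- In its favour: it is convergent, and C9 would come from a stereospecific process on a small alcohol obtainable in high optical purity. That is better than depending on the optical purity of 3, and it would make the four-step degradation of 3 unnecessary. The carbinol also emerges unprotected.
- Against it here: A5 still needs C1, C3, C5 and the methylidene, so all of the ring chemistry of the chosen route must be run on a boron-terminated two-carbon chain. The secondary C5 bromide and the allylic silyl ether would have to survive an organolithium carbenoid and a peroxide work-up. C3 would still need desilylation and an Appel reaction next to a free tertiary alcohol, which is equal to the chosen plan.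
- Comparison: better on the source of C9 stereochemistry, equal on the endgame, equal or slightly longer in steps, and weaker on functional-group tolerance in its key step.

Alternative 3: The cuts are C1–C6 and C4–C5. In the forward sense, Cu(OTf)2 with a chiral bis(oxazoline) would promote Mukaiyama–Michael attack of the silyloxydiene A7 on the alkylidene malonate A8, followed by intramolecular Michael closure to the cyclohexanone A6.
- In its favour: ring, quaternary carbon and C1 would all be made in one catalytic asymmetric event from acyclic material. That is a more convergent ring construction than starting from a preformed ring. It is equal to the chosen plan in letting a chiral copper catalyst set C1.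
- Against it here: A6 carries its functionality in the wrong places. The ketone is at C2, needing methylenation beside an epimerisable C1. The geminal diester at C5 must become a single equatorial bromide, and a halodecarboxylation would be radical-based and not stereocontrolled. C3 has no handle at all. A β,β-disubstituted alkylidene malonate is also a reluctant acceptor.
- Comparison: elegant on ring formation, but structurally mismatched with the target's substitution pattern and much longer after the key step.

Key step: step 6

## Route

Step 1
Reactants: 1 4,4-dimethylcyclohex-2-en-1-one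
Product: 2 4,4-dimethylcyclohexa-2,5-dien-1-one
Conditions: DDQ (1.3 equiv), 1,4-dioxane, reflux
Reagents that add atoms: none
Why: Quinone dehydrogenation of an enone through its cross-conjugated dienol: DDQ abstracts hydride from the carbon β to the carbonyl on the saturated side and the oxygen-bound proton is lost. The quaternary ring carbon blocks aromatisation, so the cross-conjugated dienone is the end point.

Step 2
Reactants: 3 (S)-linalool
Product: 4 triethyl{[(3S)-3,7-dimethylocta-1,6-dien-3-yl]oxy}silane
Conditions: TESOTf, 2,6-lutidine, CH2Cl2, −78 → 0 °C
Reagents that add atoms: triethylsilyl trifluoromethanesulfonate, CC[Si](CC)(CC)OS(=O)(=O)C(F)(F)F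
Why: Silyl triflate silylation of a hindered tertiary alcohol; the stereocentre is not involved, and the triethylsilyl ether is stable to ozone, chlorite, radicals and organozinc chemistry.

Step 3
Reactants: 4 triethyl{[(3S)-3,7-dimethylocta-1,6-dien-3-yl]oxy}silane
Product: 6 (4S)-4-methyl-4-(triethylsilyloxy)hex-5-enoic acid, via aldehyde 5 (not isolated)
Conditions: O3, CH2Cl2, −78 °C (Sudan Red 7B end point); PPh3, −78 °C → rt; concentrate; NaClO2, NaH2PO4, 2-methylbut-2-ene, t-BuOH/H2O, 0 °C → rt
Reagents that add atoms: ozone, [O-][O+]=O; sodium chlorite, [Na+].[O-]Cl=O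
Why: Ozonolysis is selective for the electron-rich trisubstituted alkene over the vinyl group, which is monosubstituted and inductively deactivated by the allylic silyloxy group; the dye marks the end point. Pinnick oxidation of the crude aldehyde with a hypochlorite scavenger then gives the acid without touching the vinyl group or the silyl ether.

Step 4
Reactants: 6 (4S)-4-methyl-4-(triethylsilyloxy)hex-5-enoic acid
Product: 8 (3S)-5-iodo-3-methyl-3-(triethylsilyloxy)pent-1-ene, via thiohydroxamate ester 7 (not isolated)
Conditions: N-hydroxypyridine-2-thione, DCC, 4-(dimethylamino)pyridine (cat.), CH2Cl2, 0 °C → rt, dark; then CHI3, PhCF3, visible light, rt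
Reagents that add atoms: iodoform, IC(I)I
Why: Barton decarboxylative iodination: the acyloxy radical from 7 loses CO2 and the primary radical abstracts iodine from iodoform in a chain. The radical has only unfavourable four-exo and five-endo cyclisation modes onto the vinyl group, the conditions are neutral so the γ-silyloxy acid cannot lactonise, and the stereocentre is untouched.

Step 5
Reactants: 8 (3S)-5-iodo-3-methyl-3-(triethylsilyloxy)pent-1-ene
Product: 9 bis[(3S)-3-methyl-3-(triethylsilyloxy)pent-4-en-1-yl]zinc
Conditions: 8 (2 equiv for each equiv of 9 to be formed), Et2Zn (neat, 5 equiv per 8), CuI (0.3 mol %), 50 °C; then 50 °C/0.1 mmHg to remove EtI and excess Et2Zn; residue taken up in toluene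
Reagents that add atoms: diethylzinc, CC[Zn]CC; second molecule of iodide 8, C=C[C@@](C)(O[Si](CC)(CC)CC)CCI
Why: Copper-catalysed iodine–zinc exchange of a primary alkyl iodide: each zinc atom ends up with two side chains, so two molecules of 8 are consumed for every molecule of 9 and two molecules of ethyl iodide are released. Evaporation of ethyl iodide and of the excess diethylzinc drives the exchange and the redistribution of alkyl groups on zinc to the salt-free homoleptic dialkylzinc required for enantioselective copper catalysis. A γ-silyloxy group does not eliminate from an alkylzinc, and the stereocentre is not involved.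

Step 6
Reactants: 2 4,4-dimethylcyclohexa-2,5-dien-1-one; 9 bis[(3S)-3-methyl-3-(triethylsilyloxy)pent-4-en-1-yl]zinc; 10 N,N-dimethylmethyleneiminium iodide
Product: 12 (5R,6S)-6-[(dimethylamino)methyl]-4,4-dimethyl-5-[(3S)-3-methyl-3-(triethylsilyloxy)pent-4-en-1-yl]cyclohex-2-en-1-one, via alkylzinc dienolate 11 (not isolated)
Conditions: Cu(OTf)2 (3 mol %), (S)-1,1'-binaphthalene-2,2'-diyl N,N-bis[(R)-1-phenylethyl]phosphoramidite (6 mol %), 2 (1.15 equiv), 9 (1.0 equiv), toluene, −30 °C; then 10 (1.5 equiv), THF, −30 → 0 °C; aq NH4Cl
Reagents that add atoms: none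
Why: Divalent Cu(OTf)2 is reduced by 9 to a monovalent copper phosphoramidite complex; transmetalation gives an alkylcopper that π-complexes one enone arm of 2 and delivers C7 to C1, leaving alkylzinc dienolate 11, which then attacks the iminium carbon of 10 through C2 in a Mannich reaction. The closest known reaction type is the copper–phosphoramidite-catalysed conjugate addition of dialkylzincs to 4,4-disubstituted cyclohexadienones and cyclohexenones with electrophilic trapping of the zinc enolate. No ring is closed; the two skeletal bonds C1–C7 and C2–CH2N are formed. C1 is set by the ligand: the (S,R,R) ligand is chosen because its known sense with cyclohex-2-enone corresponds to the (R) centre needed here, the enantiomeric ligand being the remedy should the sense differ, and the remote C9 centre of 9 cannot bias the outcome. C2 is set by the substrate: the iminium ion approaches the dienolate anti to the new C1 chain, giving the trans product with both groups equatorial, which is also the thermodynamic arrangement. The two enone arms of 2 are equivalent, so only face selectivity is required; over-addition is avoided because the first adduct is stored as enolate 11, no dialkylzinc is left when the enone of 12 is released since 9 is the limiting component, and the alkylzinc iodide left after the Mannich step is a poor donor. The vinyl and silyloxy groups of 9 are inert to the organocopper species.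

Step 7
Reactants: 12 (5R,6S)-6-[(dimethylamino)methyl]-4,4-dimethyl-5-[(3S)-3-methyl-3-(triethylsilyloxy)pent-4-en-1-yl]cyclohex-2-en-1-one
Product: 13 (2S,3R,5R)-2-[(dimethylamino)methyl]-4,4-dimethyl-3-[(3S)-3-methyl-3-(triethylsilyloxy)pent-4-en-1-yl]-5-(4,4,5,5-tetramethyl-1,3,2-dioxaborolan-2-yl)cyclohexan-1-one
Conditions: CuCl (5 mol %), bis[2-(diphenylphosphino)phenyl] ether (5 mol %), NaOt-Bu (10 mol %), B2pin2 (1.2 equiv), MeOH (2 equiv), THF, rt
Reagents that add atoms: bis(pinacolato)diboron, CC1(C)OB(B2OC(C)(C)C(C)(C)O2)OC1(C)C
Why: Copper-catalysed conjugate borylation of the remaining enone arm: the copper–boryl species adds boron to C5 by axial attack on the half-chair that keeps the C1 and C2 groups equatorial. That face is anti to the C1 chain and anti to the pseudoaxial C6 methyl, so the C5–B bond is axial and trans to the chain. Catalytic base at room temperature should leave the β-amino ketone intact.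

Step 8
Reactants: 13 (2S,3R,5R)-2-[(dimethylamino)methyl]-4,4-dimethyl-3-[(3S)-3-methyl-3-(triethylsilyloxy)pent-4-en-1-yl]-5-(4,4,5,5-tetramethyl-1,3,2-dioxaborolan-2-yl)cyclohexan-1-one
Product: 15 (3S,5R)-4,4-dimethyl-2-methylidene-3-[(3S)-3-methyl-3-(triethylsilyloxy)pent-4-en-1-yl]-5-(4,4,5,5-tetramethyl-1,3,2-dioxaborolan-2-yl)cyclohexan-1-one, via methiodide 14 (not isolated)
Conditions: MeI (5 equiv), CH2Cl2, rt; then sat. aq NaHCO3, rt
Reagents that add atoms: none
Why: Quaternisation of the Mannich base followed by E1cB loss of trimethylamine, the standard α-methylenation sequence; it needs no oxidant, so the C–B bond is safe, and the C2 stereocentre is deliberately erased. Product 15 is used promptly in dilute solution because α-methylene ketones can dimerise.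

Step 9
Reactants: 15 (3S,5R)-4,4-dimethyl-2-methylidene-3-[(3S)-3-methyl-3-(triethylsilyloxy)pent-4-en-1-yl]-5-(4,4,5,5-tetramethyl-1,3,2-dioxaborolan-2-yl)cyclohexan-1-one
Product: 16 (1R,3S,5R)-4,4-dimethyl-2-methylidene-3-[(3S)-3-methyl-3-(triethylsilyloxy)pent-4-en-1-yl]-5-(4,4,5,5-tetramethyl-1,3,2-dioxaborolan-2-yl)cyclohexan-1-ol
Conditions: (S)-2-methyl-CBS-oxazaborolidine [(S)-1-methyl-3,3-diphenyltetrahydro-1H,3H-pyrrolo[1,2-c][1,3,2]oxazaborole] (0.5 equiv), catecholborane (1.8 equiv), toluene, −78 °C; MeOH, then aq NaHCO3
Reagents that add atoms: none
Why: Corey–Bakshi–Shibata 1,2-reduction of an enone under reagent control: with the fully substituted methylidene carbon C2 as the large group and C4H2 as the small one, the (S)-catalyst delivers hydride to the face that gives the (R)-carbinol, with the C3–O bond cis to the C1 chain and trans to the C5 boron. The ring of 15 has two sp2 carbons and can also react through the chair with boron equatorial and the chain axial, in which that same face is the open one, so substrate and reagent are expected to cooperate. Catecholborane at −78 °C avoids alkene hydroboration and 1,4-reduction.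

Step 10
Reactants: 16 (1R,3S,5R)-4,4-dimethyl-2-methylidene-3-[(3S)-3-methyl-3-(triethylsilyloxy)pent-4-en-1-yl]-5-(4,4,5,5-tetramethyl-1,3,2-dioxaborolan-2-yl)cyclohexan-1-ol
Product: 17 triethyl{[(1R,3S,5R)-4,4-dimethyl-2-methylidene-3-[(3S)-3-methyl-3-(triethylsilyloxy)pent-4-en-1-yl]-5-(4,4,5,5-tetramethyl-1,3,2-dioxaborolan-2-yl)cyclohexyl]oxy}silane
Conditions: TESCl, imidazole, 4-(dimethylamino)pyridine (cat.), CH2Cl2, 0 °C → rt
Reagents that add atoms: chlorotriethylsilane, CC[Si](Cl)(CC)CC
Why: Standard silylation of a secondary alcohol; the hydroxyl must be masked before an aryllithium and an electrophilic bromine source are used, and using the same silyl group as at C9 lets one fluoride step remove both.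

Step 11
Reactants: 17 triethyl{[(1R,3S,5R)-4,4-dimethyl-2-methylidene-3-[(3S)-3-methyl-3-(triethylsilyloxy)pent-4-en-1-yl]-5-(4,4,5,5-tetramethyl-1,3,2-dioxaborolan-2-yl)cyclohexyl]oxy}silane
Product: 19 {[(1R,3R,5S)-5-bromo-4,4-dimethyl-2-methylidene-3-[(3S)-3-methyl-3-(triethylsilyloxy)pent-4-en-1-yl]cyclohexyl]oxy}triethylsilane, via lithium arylboronate complex 18 (not isolated)
Conditions: 1-bromo-3,5-bis(trifluoromethyl)benzene, n-BuLi, THF, −78 °C; then 17, −78 °C; then NBS (1.2 equiv), THF, −78 °C → rt
Reagents that add atoms: N-bromosuccinimide, O=C1CCC(=O)N1Br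
Why: Stereospecific bromodeboronation of a secondary boronic ester through its electron-poor aryl ate complex: the electrophilic bromine attacks C5 on the side opposite to boron (SE2 with inversion), so the axial, trans C5–B bond becomes the equatorial C5–Br bond cis to the C1 chain. This is the configuration that substitution at this neopentyl carbon could not deliver. At −78 °C the ate complex is far more nucleophilic than either alkene.

Step 12
Reactants: 19 {[(1R,3R,5S)-5-bromo-4,4-dimethyl-2-methylidene-3-[(3S)-3-methyl-3-(triethylsilyloxy)pent-4-en-1-yl]cyclohexyl]oxy}triethylsilane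
Product: 20 (1R,3R,5S)-5-bromo-3-[(3S)-3-hydroxy-3-methylpent-4-en-1-yl]-4,4-dimethyl-2-methylidenecyclohexan-1-ol
Conditions: TBAF (3 equiv), THF, 0 °C → rt
Reagents that add atoms: none
Why: Fluoride cleavage of both triethylsilyl ethers; the equatorial neopentyl C5 bromide has no antiperiplanar hydrogen and cannot be reached by backside attack, so it should survive the basic fluoride.

Step 13
Reactants: 20 (1R,3R,5S)-5-bromo-3-[(3S)-3-hydroxy-3-methylpent-4-en-1-yl]-4,4-dimethyl-2-methylidenecyclohexan-1-ol
Product: 21 (3S)-5-[(1S,3S,5S)-3,5-dibromo-2,2-dimethyl-6-methylidenecyclohexyl]-3-methylpent-1-en-3-ol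
Conditions: CBr4 (1.3 equiv), PPh3 (1.4 equiv), CH2Cl2, −20 → 0 °C
Reagents that add atoms: carbon tetrabromide, BrC(Br)(Br)Br
Why: Appel reaction: the less hindered secondary allylic hydroxyl forms the alkoxyphosphonium ion and bromide displaces it by SN2 from the unhindered axial direction, inverting C3 to the axial bromide trans to the C1 chain and the C5 bromine. The equatorial C–O bond lies near the nodal plane of the methylidene π bond, which disfavours SN2', and the hindered tertiary C9 hydroxyl is activated far more slowly.

## Compound list

1 | 4,4-dimethylcyclohex-2-en-1-one | CC1(C)CCC(=O)C=C1 | starting material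
2 | 4,4-dimethylcyclohexa-2,5-dien-1-one | O=C1C=CC(C)(C)C=C1 | intermediate
3 | (S)-linalool, (3S)-3,7-dimethylocta-1,6-dien-3-ol | C=C[C@@](C)(O)CCC=C(C)C | starting material
4 | triethyl{[(3S)-3,7-dimethylocta-1,6-dien-3-yl]oxy}silane | C=C[C@@](C)(O[Si](CC)(CC)CC)CCC=C(C)C | intermediate
5 | (4S)-4-methyl-4-(triethylsilyloxy)hex-5-enal | C=C[C@@](C)(O[Si](CC)(CC)CC)CCC=O | intermediate (not isolated)
6 | (4S)-4-methyl-4-(triethylsilyloxy)hex-5-enoic acid | C=C[C@@](C)(O[Si](CC)(CC)CC)CCC(=O)O | intermediate
7 | 2-thioxopyridin-1(2H)-yl (4S)-4-methyl-4-(triethylsilyloxy)hex-5-enoate | C=C[C@@](C)(O[Si](CC)(CC)CC)CCC(=O)ON1C=CC=CC1=S | intermediate (not isolated)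
8 | (3S)-5-iodo-3-methyl-3-(triethylsilyloxy)pent-1-ene | C=C[C@@](C)(O[Si](CC)(CC)CC)CCI | intermediate
9 | bis[(3S)-3-methyl-3-(triethylsilyloxy)pent-4-en-1-yl]zinc | C=C[C@@](C)(O[Si](CC)(CC)CC)CC[Zn]CC[C@@](C)(C=C)O[Si](CC)(CC)CC | intermediate
10 | N,N-dimethylmethyleneiminium iodide | C=[N+](C)C.[I-] | starting material
11 | {[(3R)-4,4-dimethyl-3-[(3S)-3-methyl-3-(triethylsilyloxy)pent-4-en-1-yl]cyclohexa-1,5-dien-1-yl]oxy}[(3S)-3-methyl-3-(triethylsilyloxy)pent-4-en-1-yl]zinc | C=C[C@@](C)(O[Si](CC)(CC)CC)CC[C@@H]1C=C(O[Zn]CC[C@@](C)(C=C)O[Si](CC)(CC)CC)C=CC1(C)C | intermediate (not isolated)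
12 | (5R,6S)-6-[(dimethylamino)methyl]-4,4-dimethyl-5-[(3S)-3-methyl-3-(triethylsilyloxy)pent-4-en-1-yl]cyclohex-2-en-1-one | C=C[C@@](C)(O[Si](CC)(CC)CC)CC[C@@H]1[C@@H](CN(C)C)C(=O)C=CC1(C)C | intermediate
13 | (2S,3R,5R)-2-[(dimethylamino)methyl]-4,4-dimethyl-3-[(3S)-3-methyl-3-(triethylsilyloxy)pent-4-en-1-yl]-5-(4,4,5,5-tetramethyl-1,3,2-dioxaborolan-2-yl)cyclohexan-1-one | C=C[C@@](C)(O[Si](CC)(CC)CC)CC[C@@H]1[C@@H](CN(C)C)C(=O)C[C@@H](B2OC(C)(C)C(C)(C)O2)C1(C)C | intermediate
14 | N-methyl quaternary ammonium iodide of 13, with a (trimethylammonio)methyl group at C2 | C=C[C@@](C)(O[Si](CC)(CC)CC)CC[C@@H]1[C@@H](C[N+](C)(C)C)C(=O)C[C@@H](B2OC(C)(C)C(C)(C)O2)C1(C)C.[I-] | intermediate (not isolated)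
15 | (3S,5R)-4,4-dimethyl-2-methylidene-3-[(3S)-3-methyl-3-(triethylsilyloxy)pent-4-en-1-yl]-5-(4,4,5,5-tetramethyl-1,3,2-dioxaborolan-2-yl)cyclohexan-1-one | C=C[C@@](C)(O[Si](CC)(CC)CC)CC[C@@H]1C(=C)C(=O)C[C@@H](B2OC(C)(C)C(C)(C)O2)C1(C)C | intermediate
16 | (1R,3S,5R)-4,4-dimethyl-2-methylidene-3-[(3S)-3-methyl-3-(triethylsilyloxy)pent-4-en-1-yl]-5-(4,4,5,5-tetramethyl-1,3,2-dioxaborolan-2-yl)cyclohexan-1-ol | C=C[C@@](C)(O[Si](CC)(CC)CC)CC[C@@H]1C(=C)[C@H](O)C[C@@H](B2OC(C)(C)C(C)(C)O2)C1(C)C | intermediate
17 | triethyl{[(1R,3S,5R)-4,4-dimethyl-2-methylidene-3-[(3S)-3-methyl-3-(triethylsilyloxy)pent-4-en-1-yl]-5-(4,4,5,5-tetramethyl-1,3,2-dioxaborolan-2-yl)cyclohexyl]oxy}silane | C=C[C@@](C)(O[Si](CC)(CC)CC)CC[C@@H]1C(=C)[C@H](O[Si](CC)(CC)CC)C[C@@H](B2OC(C)(C)C(C)(C)O2)C1(C)C | intermediate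
18 | lithium [3,5-bis(trifluoromethyl)phenyl] ate complex of boronic ester 17 (aryl group on tetracoordinate boron at C5) | C=C[C@@](C)(O[Si](CC)(CC)CC)CC[C@@H]1C(=C)[C@H](O[Si](CC)(CC)CC)C[C@@H]([B-]2(c3cc(C(F)(F)F)cc(C(F)(F)F)c3)OC(C)(C)C(C)(C)O2)C1(C)C.[Li+] | intermediate (not isolated)
19 | {[(1R,3R,5S)-5-bromo-4,4-dimethyl-2-methylidene-3-[(3S)-3-methyl-3-(triethylsilyloxy)pent-4-en-1-yl]cyclohexyl]oxy}triethylsilane | C=C[C@@](C)(O[Si](CC)(CC)CC)CC[C@@H]1C(=C)[C@H](O[Si](CC)(CC)CC)C[C@H](Br)C1(C)C | intermediate
20 | (1R,3R,5S)-5-bromo-3-[(3S)-3-hydroxy-3-methylpent-4-en-1-yl]-4,4-dimethyl-2-methylidenecyclohexan-1-ol | C=C[C@@](C)(O)CC[C@@H]1C(=C)[C@H](O)C[C@H](Br)C1(C)C | intermediate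
21 | (3S)-5-[(1S,3S,5S)-3,5-dibromo-2,2-dimethyl-6-methylidenecyclohexyl]-3-methylpent-1-en-3-ol | C=C[C@@](C)(O)CC[C@@H]1C(=C)[C@@H](Br)C[C@H](Br)C1(C)C | target

## Step count and least certain steps

Total step count: 13. Longest linear sequence: 12 steps (3 to 21, steps 2–13); the one-step branch from 1 joins at step 6.

Step 6 (key step).
- What may go wrong: incomplete aminomethylation of the zinc dienolate, because zinc enolates are weak nucleophiles and the iminium salt is poorly soluble in toluene. The enolate would then be protonated on work-up, or the enone freed in the flask would take up a second alkyl group from residual alkylzinc species. A second concern is erosion of face selectivity at a β-carbon flanked by the quaternary centre.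
- Fallback, setting out from 2 and 9 and coming back at 12: the same copper-catalysed addition is run, but dienolate 11 is silylated in the flask (TMSCl, Et3N) to the isolable trimethylsilyl dienol ether F1. The enantiomeric purity can be checked at that stage. F1 is then aminomethylated with 10 in CH2Cl2 (Mannich reaction of a silyl enol ether, regiospecific at C2 and anti to the C1 chain), which returns to 12.

Step 9.
- What may go wrong: poor facial selectivity if the intrinsic bias of the flexible α-methylene ketone opposes the catalyst. The chair with axial boron exposes the other carbonyl face. Conjugate reduction of the s-cis enone by uncatalysed catecholborane is a second risk.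
- Fallback, setting out from 15 and coming back at 16: reduction with the enantiomeric (R)-catalyst, which would then be the matched case, gives the C3-epimeric alcohol F2. Mitsunobu inversion (4-nitrobenzoic acid, PPh3, DIAD, THF) gives the inverted 4-nitrobenzoate F3, and methanolysis (K2CO3, MeOH) returns to 16.

Step 11.
- What may go wrong: slow or incomplete ate-complex formation at a boron flanked by the quaternary carbon, or leakage into single-electron pathways that erode the inversion. A radical at C5 would be brominated from the axial direction and give the wrong epimer.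
- Fallback, setting out from 17 and coming back at 19: both alkenes are masked as vicinal dibromides (Br2, CH2Cl2, −78 °C), giving the tetrabromo boronate F4. Base-induced halogenolysis of its methoxide ate complex (NaOMe, then Br2, MeOH/THF, −78 °C) is then used; this is a small nucleophile on boron and a two-electron displacement with inversion at carbon, and gives the pentabromide F5. Zinc dust in AcOH/Et2O at 0 °C regenerates both alkenes without touching the isolated neopentyl bromide and returns to 19.

Step 13.
- What may go wrong: allylic transposition, since the axial allylic bromide, once formed, is well aligned for SN2' attack by bromide and can drift to the more stable primary allylic bromide with an endocyclic alkene. Participation of the free tertiary C9 hydroxyl (competing activation or ether formation) is the second risk.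
- Fallback, setting out from 19 and coming back at 21: the secondary allylic silyl ether alone is cleaved (PPTS, MeOH/CH2Cl2, 0 °C) to the mono-silyl ether F6, so that C9 stays masked. The Appel reaction at low temperature then gives the silyl-protected dibromide F7, and HF·pyridine in THF at 0 °C removes the tertiary silyl ether under non-basic conditions with a poorly nucleophilic fluoride, giving 21.

## Further compounds

F1 | step 6 | trimethyl{[(3R)-4,4-dimethyl-3-[(3S)-3-methyl-3-(triethylsilyloxy)pent-4-en-1-yl]cyclohexa-1,5-dien-1-yl]oxy}silane | C=C[C@@](C)(O[Si](CC)(CC)CC)CC[C@@H]1C=C(O[Si](C)(C)C)C=CC1(C)C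
F2 | step 9 | (1S,3S,5R)-4,4-dimethyl-2-methylidene-3-[(3S)-3-methyl-3-(triethylsilyloxy)pent-4-en-1-yl]-5-(4,4,5,5-tetramethyl-1,3,2-dioxaborolan-2-yl)cyclohexan-1-ol | C=C[C@@](C)(O[Si](CC)(CC)CC)CC[C@@H]1C(=C)[C@@H](O)C[C@@H](B2OC(C)(C)C(C)(C)O2)C1(C)C
F3 | step 9 | (1R,3S,5R)-4,4-dimethyl-2-methylidene-3-[(3S)-3-methyl-3-(triethylsilyloxy)pent-4-en-1-yl]-5-(4,4,5,5-tetramethyl-1,3,2-dioxaborolan-2-yl)cyclohexyl 4-nitrobenzoate | C=C[C@@](C)(O[Si](CC)(CC)CC)CC[C@@H]1C(=C)[C@H](OC(=O)c2ccc(cc2)[N+](=O)[O-])C[C@@H](B3OC(C)(C)C(C)(C)O3)C1(C)C
F4 | step 11 | tetrabromide of 17 with both alkenes as vicinal dibromides (C2 bromo and bromomethyl, C10 and C11 bromo); configuration at C1, C3, C5 and C9 as in 17, mixture at the new C2 and C10 centres | BrCC(Br)[C@@](C)(O[Si](CC)(CC)CC)CC[C@@H]1C(Br)(CBr)[C@H](O[Si](CC)(CC)CC)C[C@@H](B2OC(C)(C)C(C)(C)O2)C1(C)C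
F5 | step 11 | pentabromide from F4 with the C5 boronate replaced by bromine with inversion; mixture at the C2 and C10 centres | BrCC(Br)[C@@](C)(O[Si](CC)(CC)CC)CC[C@@H]1C(Br)(CBr)[C@H](O[Si](CC)(CC)CC)C[C@H](Br)C1(C)C
F6 | step 13 | (1R,3R,5S)-5-bromo-4,4-dimethyl-2-methylidene-3-[(3S)-3-methyl-3-(triethylsilyloxy)pent-4-en-1-yl]cyclohexan-1-ol | C=C[C@@](C)(O[Si](CC)(CC)CC)CC[C@@H]1C(=C)[C@H](O)C[C@H](Br)C1(C)C
F7 | step 13 | triethyl{[(3S)-5-[(1S,3S,5S)-3,5-dibromo-2,2-dimethyl-6-methylidenecyclohexyl]-3-methylpent-1-en-3-yl]oxy}silane | C=C[C@@](C)(O[Si](CC)(CC)CC)CC[C@@H]1C(=C)[C@@H](Br)C[C@H](Br)C1(C)C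
A1 | alternative 1 | (1R,3S,5R)-4,4-dimethyl-2-methylidene-3-[(3S)-3-methyl-3-(triethylsilyloxy)pent-4-en-1-yl]-5-(4,4,5,5-tetramethyl-1,3,2-dioxaborolan-2-yl)cyclohexan-1-ol (identical with 16) | C=C[C@@](C)(O[Si](CC)(CC)CC)CC[C@@H]1C(=C)[C@H](O)C[C@@H](B2OC(C)(C)C(C)(C)O2)C1(C)C
A2 | alternative 1 | (3R,5S,8S)-5-(1-iodoethenyl)-4,4,8-trimethyl-3-(4,4,5,5-tetramethyl-1,3,2-dioxaborolan-2-yl)-8-(triethylsilyloxy)dec-9-enal | C=C[C@@](C)(O[Si](CC)(CC)CC)CC[C@H](C(I)=C)C(C)(C)[C@@H](CC=O)B1OC(C)(C)C(C)(C)O1
A3 | alternative 2 | (3S)-5-[(1R,3S,5R)-3-bromo-5-(tert-butyldimethylsilyloxy)-2,2-dimethyl-6-methylidenecyclohexyl]-3-methylpent-1-en-3-ol | C=C[C@@](C)(O)CC[C@@H]1C(=C)[C@H](O[Si](C)(C)C(C)(C)C)C[C@H](Br)C1(C)C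
A4 | alternative 2 | (2R)-but-3-en-2-yl N,N-di(propan-2-yl)carbamate | C[C@@H](OC(=O)N(C(C)C)C(C)C)C=C
A5 | alternative 2 | 2-{2-[(1R,3S,5R)-3-bromo-5-(tert-butyldimethylsilyloxy)-2,2-dimethyl-6-methylidenecyclohexyl]ethyl}-4,4,5,5-tetramethyl-1,3,2-dioxaborolane | CC1(C)OB(CC[C@@H]2C(=C)[C@H](O[Si](C)(C)C(C)(C)C)C[C@H](Br)C2(C)C)OC1(C)C
A6 | alternative 3 | dimethyl (3S)-2,2-dimethyl-3-[(3S)-3-methyl-3-(triethylsilyloxy)pent-4-en-1-yl]-4-oxocyclohexane-1,1-dicarboxylate | C=C[C@@](C)(O[Si](CC)(CC)CC)CC[C@@H]1C(=O)CCC(C(=O)OC)(C(=O)OC)C1(C)C
A7 | alternative 3 | triethyl{[(3S,6Z)-3-methyl-7-(trimethylsilyloxy)nona-1,6,8-trien-3-yl]oxy}silane | C=C[C@@](C)(O[Si](CC)(CC)CC)CC/C=C(\O[Si](C)(C)C)C=C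
A8 | alternative 3 | dimethyl 2-(propan-2-ylidene)propanedioate | CC(C)=C(C(=O)OC)C(=O)OC
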